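(Readings and results were computed for an exercise, and the scatter is random.)

At 8.0 h someone reads the larch flask, which is the flask asked about, and two chemists dispute what it holds then and what can still be gained.

the same everywhere: precatalyst 6.4 mM
- larch: left-handed substrate 0.10 M; right-handed substrate 0.10 M; reagent 0.11 M; temperature 110 °C; the very flask that is asked about, followed so far
- cedar: left-handed substrate 0.20 M; right-handed substrate 0.20 M; reagent 0.11 M; temperature 95 °C; run made earlier
- flask: left-handed substrate 0.10 M; right-handed substrate 0.10 M; reagent 0.110 M; temperature 110 °C; time 8.0 h

| run | time / min | left-handed product / % | left-handed substrate / % |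
|---|---|---|---|
| larch | 25.0 | 8.0 | 40.9 |
| larch | 50.0 | 8.3 | 42.1 |
| larch | 120 | 7.3 | 42.4 |
| larch | 300 | 9.8 | 42.9 |
| cedar | 8.00 | 2.7 | 45.1 |
| cedar | 15.0 | 6.7 | 42.9 |
| cedar | 25.0 | 9.3 | 38.6 |
| cedar | 40.0 | 13.6 | 35.7 |

(readings scatter by 1 percentage point)

- free catalyst is single-handed; left-handed substrate and right-handed substrate are mirror images of each other, charged as a racemate, each of them at the stated concentration
- removed left-handed product is counted in
- additions bring no volume worth counting

- grey: at 8.0 h add precatalyst, 100% of the amount charged, then wait 8.0 h
- ochre: at 8.0 h add reagent, 50.0% of the amount charged, then wait 8.0 h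
- green: change nothing and wait 8.0 h more
- violet: at 8.0 h take out 90% of the left-handed product then present, then wait 8.0 h
- blue: at 8.0 h raise the temperature by 20 K, then wait 8.0 h

- left-handed product, in percent of the left-handed substrate and right-handed substrate together first charged, at 8.0 h
- what to do for the largest gain in left-handed product; "none" if nothing gains more than 2 percentage points (grey / ochre / green / violet / blue / none)
- left-handed product present, with what was taken out counted in, in percent of the left-handed substrate and right-handed substrate together first charged, after ochre
- left-handed product present, with what was taken out counted in, in percent of the left-handed substrate and right-handed substrate together first charged, after green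

Look first at the larch readings: left-handed product stands at 8.0% at 25.0 min and at 9.8% at 300 min, with a scatter of 1 percentage point. The mean of the 4 readings is 8.35%, which is 0.0167 M of left-handed product.

The reagent chemist calls the reagent the limiting reagent: the hot larch flask loses it somehow, and the stall marks its end. On that view ochre, adding 50.0% of the charge, gains 4.2 points. But the cedar flask, with the same reagent charge though at 95 °C and with 0.20 M of each substrate, reads 0.0544 M by 40.0 min, more than the larch stall, and its readings are still climbing then.

The catalyst chemist divides instead. The stall over the charged 6.4 mM gives 2.61. This is N, left-handed product made per precatalyst charged before the catalyst dies, the turnover number. Each catalyst either turns over or dies, so on this view N is a ratio of two rates and belongs to one set of conditions: cedar, which differs in temperature and in substrates, already reads 8.50. If turnover goes with reagent and death does not, then N goes in proportion to the reagent charge, with temperature and substrates held fixed. So on this view waiting and ochre gain nothing in the larch flask, and a fresh dose of 100% of the precatalyst charge, if N stayed the same, gains 8.3 points.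

The forecast takes the catalyst side, “So the catalyst most likely dies at 110 °C, after about 2.6 turnovers.” It gives 8.5% now, grey as best, 8.6% after ochre and 8.6% after green. For the fresh dose it expects about 7 points.

The flask gives 8.33%, 8.33% after ochre, 8.33% after green, and grey as best, gaining 5.9 points.

    free catalyst + left-handed substrate ⇌ catalyst intermediate A (K = 10.0 M⁻¹, k = 35.0 M⁻¹ s⁻¹, Ea = 58.0 kJ mol⁻¹, ΔH = −25.0 kJ mol⁻¹)
    free catalyst + right-handed substrate ⇌ catalyst intermediate B (K = 5.20 M⁻¹, k = 130 M⁻¹ s⁻¹, Ea = 51.0 kJ mol⁻¹, ΔH = −18.0 kJ mol⁻¹)
    reagent + catalyst intermediate A → free catalyst + left-handed product (k = 1.70 M⁻¹ s⁻¹, Ea = 48.0 kJ mol⁻¹)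
    reagent + catalyst intermediate B → free catalyst + right-handed product (k = 0.200 M⁻¹ s⁻¹, Ea = 64.0 kJ mol⁻¹)
    reagent ⇌ dormant form (K = 6.20, k = 0.110 s⁻¹, Ea = 86.0 kJ mol⁻¹, ΔH = 29.0 kJ mol⁻¹)
    free catalyst → spent catalyst (k = 0.00820 s⁻¹, Ea = 97.0 kJ mol⁻¹)
    precatalyst → free catalyst (k = 0.00950 s⁻¹, Ea = 96.0 kJ mol⁻¹)
    (constants at 110 °C)

At 480 min spent catalyst is 100% of the catalyst. Against the 8.3 points that N offered for grey, the flask gives 5.9 points. The reagent chemist keeps the starting charge, though not the addition at 8.0 h: the answer to "now" has moved by 5 points at a reagent charge of 0.0416 M. For a neighbour flask charged with 0.044 M of reagent, N scales to 1.04, which gives 3.34% of left-handed product. The computed neighbour gives 3.52%.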